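I started from amounts. Blue, with L (the substrate) at 2.3 M and X (the reagent) at 0.55 M, held J (the product) at 20 % at 40.0 min and at 26 % at 80.0 min. One X per J gives blue a ceiling of 23.9 % of its L, and the last reading lies 2.1 percentage points above that, against a scatter of 2 points. So I counted turnovers: 0.550 M of X over 1.6 mM of Z (the catalyst) pays for 344 rounds of each Z, while maple's L would need 1250.

| flask | L | X | Z | temperature | remark | time |
|---|---|---|---|---|---|---|
| violet | 0.56 M | 0.55 M | 1.6 mM | 85 °C | run made earlier |  |
| ochre | 0.99 M | 0.55 M | 1.6 mM | 100 °C | run made earlier |  |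
| blue | 2.3 M | 0.55 M | 1.6 mM | 85 °C | run made earlier |  |
| maple | 2.0 M | 0.550 M | 1.6 mM | 100 °C |  | 80 min |
| birch | 0.50 M | 0.550 M | 1.6 mM | 100 °C |  | 40 min |

- violet (time / min: J / %): 10.0: 5; 30.0: 23; 50.0: 38; 80.0: 50
- ochre (time / min: J / %): 10.0: 16; 20.0: 32; 30.0: 41; 40.0: 48
- blue (time / min: J / %): 20.0: 14; 40.0: 20; 60.0: 21; 80.0: 26

(readings scatter by 2 percentage points)

* the flask that ends with the higher amount of J, in percent of the L charged, or "neither" when 2 percentage points or less lies between them (maple / birch / neither)
* final J, as a percentage of the L charged, in maple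
* final J, as a percentage of the L charged, in birch

- a reading or a percentage of J counts all its forms, free or not

The next run hung on one ratio. Maple's X ceiling, 27.5 %, is the X charge divided by the L charge, with X as the limiting reagent. Blue's reading at 40.0 min stood 3.9 points under its ceiling, and maple is hotter and runs 80 min, so I expected maple to reach its own. Birch's ratio is 110 %, so X sets no ceiling there below its L. To pass maple, birch must hold 0.138 M of J. Ochre, at the same temperature and X with about twice birch's L, held 0.158 M at 10.0 min. Even at a speed falling in step with L, I reckoned that birch would need about 19.8 min for ochre's amount, less than its 40 min. So I would charge birch's L and leave X and Z as they were.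

The forecast said birch, with 27 % for maple and 59 % for birch, reading blue to mean that “X is consumed about 1:1 and caps J”. Its birch figure came from a rate estimate; my reckoning gave no figure for birch, only that it passes maple.

Maple gave 27.5 % and birch 60.3 %, so birch ended higher.

L + Z ⇌ Z + G (K = 0.780, k = 46.0 /M/min, Ea = 66.0 kJ/mol, ΔH = 17.0 kJ/mol); X + Z + G → Z + J (k = 140 /M²/min, Ea = 65.0 kJ/mol); Z → D (k = 3.60 × 10⁻⁵ /min, Ea = 122 kJ/mol); Q ⇌ J, rate k4*(cs4 - [J]) while solid is left; crystals form when [J] > cs4 (solubility = 36.0 mM, k = 0.330 /min); (constants at 100 °C) Maple's J matched its ceiling 27.5 %, with X down to 0.883 % of its charge at 40.0 min. A neighbour of maple charged with 0.33 M of X has a ceiling of 16.5 % and gave 16.5 %. Maple's J had come to rest: ten times its time, 800 min, brings J to 27.5 %, with L still at 40.7 %. Birch's J had not, with 45.2 % of its X left at the end: ten times its time, 400 min, takes J to 98.1 %.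

All runs were generated by integration for substances that don't exist, noise included.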